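**Retrosynthetic overview**
1. Target 14 ⇐ hydrogenolysis of bis(benzyl ether) 13 ⇐ Vilsmeier formylation of acetate 11 at the ring CH para to the methoxy group ⇐ acetylation of (R)-alcohol 10.
2. 10 ⇐ one-pot three-component enantioselective conjunctive cross-coupling and oxidation of undecylmagnesium bromide 6, vinylboronic ester 7 and aryl bromide 4. The bond between the first CH2 of the undecyl chain and the carbinol carbon is made by a 1,2-shift from boron to carbon, and the ArCH2–C bond by reductive elimination.
3. Enabling feature: the side chain is Ar–CH2–CH(O)–CH2R. The carbinol carbon lies between the benzylic CH2 on the benzene ring and the first CH2 of the undecyl chain, so these two carbons map onto the two carbons of a vinylboron ate complex and the C–O bond onto its C–B bond.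
4. 4 ⇐ Dakin oxidation and bis-benzylation of 5-bromovanillin 1; 6 ⇐ 1-bromoundecane 5.
5. No ring is formed: the only ring, the benzene ring, comes from 1 with its bromine, methoxy group and both oxygen positions already fixed.

Key step: step 4

Assumption: the target stereocentre is (R). The sense of induction of the MandyPhos-type ligand in step 4 is taken by analogy, so the ligand antipode that leads to the (R)-boronic ester 9 is the one used. The configuration of 10 would be checked (Mosher esters) before going on.

**Step 1**
Reactants: 1 5-bromovanillin (3-bromo-4-hydroxy-5-methoxybenzaldehyde)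
Product: 3 2-bromo-6-methoxybenzene-1,4-diol, via aryl formate 2 (not isolated)
Conditions: 30% aq H2O2 (1.2 equiv), 2 M aq NaOH, THF, 0 °C to rt, N2; then 2 M HCl
Reagents that add atoms: hydrogen peroxide, OO
Why: Dakin oxidation, in which the hydroperoxide anion adds to the aldehyde of the para-hydroxybenzaldehyde, the electron-rich aryl group migrates to oxygen to give formate 2, and the base hydrolyses the formate in the same flask, so that the formyl carbon is exchanged for the second hydroquinone oxygen.

**Step 2**
Reactants: 3 2-bromo-6-methoxybenzene-1,4-diol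
Product: 4 2,5-bis(benzyloxy)-1-bromo-3-methoxybenzene
Conditions: BnBr (2.4 equiv), K2CO3 (3 equiv), degassed DMF, 60 °C, Ar
Reagents that add atoms: benzyl bromide, BrCc1ccccc1
Why: Williamson ether synthesis on both phenoxides with a reactive benzylic bromide, run with exclusion of air so that the hydroquinone is not oxidised to the quinone before it is alkylated.

**Step 3**
Reactants: 5 1-bromoundecane
Product: 6 undecylmagnesium bromide (titrated THF solution)
Conditions: Mg turnings (1.2 equiv), I2 (cat.), THF, rt to 50 °C
Reagents that add atoms: magnesium, [Mg]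
Why: Grignard reagent formation by insertion of magnesium into a primary alkyl C–Br bond, a standard reaction for long-chain bromides.

**Step 4**
Reactants: 4 2,5-bis(benzyloxy)-1-bromo-3-methoxybenzene; 6 undecylmagnesium bromide; 7 vinylboronic acid pinacol ester (2-ethenyl-4,4,5,5-tetramethyl-1,3,2-dioxaborolane)
Product: 10 (R)-1-[2,5-bis(benzyloxy)-3-methoxyphenyl]tridecan-2-ol, via boron ate complex 8 (not isolated), via pinacol boronate 9 (not isolated)
Conditions: 7, 6, NaOTf (CF3SO3Na, 2 equiv), THF, 0 °C to rt; then 4, Pd(OAc)2 (2 mol%), enantiopure MandyPhos ligand Fe[C5H3(CH(NMe2)Ph)(PAr2)]2 with Ar = 4-methoxy-3,5-dimethylphenyl (2.4 mol%), THF/DMSO, 40–60 °C; then 3 M aq NaOH, 30% aq H2O2, 0 °C to rt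
Reagents that add atoms: hydrogen peroxide, OO
Why: Grignard 6 adds to the boron of 7 to give the four-coordinate vinylboronate 8; zerovalent palladium inserts into the C–Br bond of 4, NaOTf strips the bromide, and the cationic arylpalladium binds the vinyl group of 8 and induces a 1,2-metallate shift in which the undecyl group moves from boron to the boron-bearing carbon anti to palladium (making the bond between the first CH2 of the undecyl chain and the future carbinol carbon) while the terminal carbon becomes bonded to palladium, after which reductive elimination makes the aryl–CH2 bond. The closest known reaction type is the palladium-catalysed enantioselective conjunctive cross-coupling of Grignard-derived vinylboron ate complexes carrying alkyl migrating groups with aryl bromides or triflates in the presence of NaOTf, followed by stereoretentive oxidation of the secondary boronic ester. No ring is closed. The single new stereocentre (the C–B, then C–O carbon) is set under catalyst control: the C2-symmetric chiral ferrocenyl bisphosphine decides which face of the bound vinyl group palladium occupies, the migration is anti to the metal, and the oxidation of 9 to 10 goes with retention, so the ligand antipode fixes the (R) configuration. The step needs chemoselectivity for the metallate shift over direct Suzuki-type transfer of the vinyl or undecyl group and over β-hydride elimination of the alkylpalladium intermediate; the saturated boron centre, the chelating bisphosphine that leaves no open coordination site and the halide-free cationic palladium should secure this, and the aryl bromide carries only one ortho substituent because the formyl group is left off until step 6.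

**Step 5**
Reactants: 10 (R)-1-[2,5-bis(benzyloxy)-3-methoxyphenyl]tridecan-2-ol
Product: 11 (R)-1-[2,5-bis(benzyloxy)-3-methoxyphenyl]tridecan-2-yl acetate
Conditions: Ac2O, pyridine, DMAP (cat.), CH2Cl2, rt
Reagents that add atoms: acetic anhydride, CC(=O)OC(C)=O
Why: DMAP-catalysed O-acylation of an unhindered secondary alcohol, which does not touch the C–O bond of the stereocentre, so the (R) configuration is kept.

**Step 6**
Reactants: 11 (R)-1-[2,5-bis(benzyloxy)-3-methoxyphenyl]tridecan-2-yl acetate
Product: 13 (R)-1-[2,5-bis(benzyloxy)-6-formyl-3-methoxyphenyl]tridecan-2-yl acetate, via iminium salt 12 (not isolated)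
Conditions: POCl3 (3 equiv), DMF, 0 °C to 60 °C; then aq NaOAc, rt
Reagents that add atoms: N,N-dimethylformamide, CN(C)C=O; water, O
Why: Vilsmeier–Haack formylation of a trialkoxybenzene, in which the ring CH next to the side chain is para to the methoxy group and ortho to a benzyloxy group (the position attacked in 1,2,4-trialkoxybenzenes and in 5-alkylresorcinol dimethyl ethers) whereas the other ring CH is wedged between two alkoxy groups, and the acetate and benzyl ethers are inert to the chloroiminium reagent.

**Step 7**
Reactants: 13 (R)-1-[2,5-bis(benzyloxy)-6-formyl-3-methoxyphenyl]tridecan-2-yl acetate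
Product: 14 (R)-1-(2-formyl-3,6-dihydroxy-5-methoxyphenyl)tridecan-2-yl acetate (target)
Conditions: H2 (1 atm), 10% Pd/C, EtOAc, rt; filtration and concentration under Ar
Reagents that add atoms: none
Why: Hydrogenolysis of the two aryl benzyl ethers over palladium on carbon in a non-protic solvent should be fast compared with reduction of the hindered, electron-rich aldehyde, and the acetate and the non-benzylic stereocentre are not affected.

**Compound list**
1 | 5-bromovanillin (3-bromo-4-hydroxy-5-methoxybenzaldehyde) | COc1cc(C=O)cc(Br)c1O | starting material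
2 | 3-bromo-4-hydroxy-5-methoxyphenyl formate | COc1cc(OC=O)cc(Br)c1O | intermediate (not isolated)
3 | 2-bromo-6-methoxybenzene-1,4-diol | COc1cc(O)cc(Br)c1O | intermediate
4 | 2,5-bis(benzyloxy)-1-bromo-3-methoxybenzene | COc1cc(OCc2ccccc2)cc(Br)c1OCc1ccccc1 | intermediate
5 | 1-bromoundecane | CCCCCCCCCCCBr | starting material
6 | undecylmagnesium bromide | CCCCCCCCCCC[Mg]Br | intermediate
7 | vinylboronic acid pinacol ester (2-ethenyl-4,4,5,5-tetramethyl-1,3,2-dioxaborolane) | C=CB1OC(C)(C)C(C)(C)O1 | starting material
8 | bromomagnesium ethenyl(undecyl)(pinacolato)borate | CCCCCCCCCCC[B-]1(C=C)OC(C)(C)C(C)(C)O1.[Mg+]Br | intermediate (not isolated)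
9 | 2-[(2R)-1-[2,5-bis(benzyloxy)-3-methoxyphenyl]tridecan-2-yl]-4,4,5,5-tetramethyl-1,3,2-dioxaborolane | CCCCCCCCCCC[C@H](Cc1cc(OCc2ccccc2)cc(OC)c1OCc1ccccc1)B1OC(C)(C)C(C)(C)O1 | intermediate (not isolated)
10 | (R)-1-[2,5-bis(benzyloxy)-3-methoxyphenyl]tridecan-2-ol | CCCCCCCCCCC[C@H](Cc1cc(OCc2ccccc2)cc(OC)c1OCc1ccccc1)O | intermediate
11 | (R)-1-[2,5-bis(benzyloxy)-3-methoxyphenyl]tridecan-2-yl acetate | CCCCCCCCCCC[C@H](Cc1cc(OCc2ccccc2)cc(OC)c1OCc1ccccc1)OC(C)=O | intermediate
12 | N-[[2-[(2R)-2-acetoxytridecyl]-3,6-bis(benzyloxy)-4-methoxyphenyl]methylidene]-N-methylmethanaminium dichlorophosphate | CCCCCCCCCCC[C@H](Cc1c(OCc2ccccc2)c(OC)cc(OCc2ccccc2)c1C=[N+](C)C)OC(C)=O.[O-]P(=O)(Cl)Cl | intermediate (not isolated)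
13 | (R)-1-[2,5-bis(benzyloxy)-6-formyl-3-methoxyphenyl]tridecan-2-yl acetate | CCCCCCCCCCC[C@H](Cc1c(OCc2ccccc2)c(OC)cc(OCc2ccccc2)c1C=O)OC(C)=O | intermediate
14 | (R)-1-(2-formyl-3,6-dihydroxy-5-methoxyphenyl)tridecan-2-yl acetate | CCCCCCCCCCC[C@H](Cc1c(O)c(OC)cc(O)c1C=O)OC(C)=O | target

**Step count and risks**
Total step count: 7. Longest linear sequence: 6 steps (1, 2, 4, 5, 6, 7); step 3 is a one-step branch.

Steps most likely to fail:

Step 4. Direct Suzuki-type transmetallation of the ate complex, slow oxidative addition into the electron-rich ortho-benzyloxy aryl bromide, or erosion of enantioselectivity may outrun the metallate shift. The fallback makes the same carbinol C–CH2 bond by carbonyl allylation instead of a boron 1,2-shift; it sets out from 4 and comes back to the route at 10. Bromine–lithium exchange on 4 (n-BuLi, THF, −78 °C) and opening of ethylene oxide (BF3·OEt2) should give 2-[2,5-bis(benzyloxy)-3-methoxyphenyl]ethanol F1. Iridium-catalysed transfer-hydrogenative allylation of this primary alcohol with allyl acetate ([Ir(cod)Cl]2, the BINAP antipode that gives the (R) product, 4-chloro-3-nitrobenzoic acid, Cs2CO3, THF, 100 °C) should give (R)-1-[2,5-bis(benzyloxy)-3-methoxyphenyl]pent-4-en-2-ol F2, whose allyl CH2 is the first carbon of the later undecyl chain. Cross-metathesis with excess 1-decene (second-generation Grubbs catalyst, RuCl2(=CHPh)(PCy3)(H2IMes), CH2Cl2, 40 °C) should give (R,E)-1-[2,5-bis(benzyloxy)-3-methoxyphenyl]tridec-4-en-2-ol F3; the alkene geometry is of no consequence. Hydrogenation of the alkene over PtO2 (H2, 1 atm, EtOAc), which spares aryl benzyl ethers, should then give 10.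

Step 6. Attack at the other ring CH (between the methoxy and benzyloxy groups) or sluggish attack at the hindered carbon may spoil the formylation. The fallback delivers the carbon through a tether from the side-chain oxygen; it sets out from 10 (replacing steps 5 and 6) and comes back at 13. Oxa-Pictet–Spengler cyclisation of 10 with dimethoxymethane (BF3·OEt2, CH2Cl2, 0 °C) can only close onto the single free ring carbon ortho to the side chain and should give (R)-5,8-bis(benzyloxy)-6-methoxy-3-undecylisochromane F4. Acylative ring opening with acetyl chloride and catalytic ZnCl2 (CH2Cl2, 0 °C) should cleave the benzylic C–O bond, whose cation is stabilised by the para methoxy group, and leave the C–O bond of the stereocentre intact, giving (R)-1-[2,5-bis(benzyloxy)-6-(chloromethyl)-3-methoxyphenyl]tridecan-2-yl acetate F5. Kornblum-type oxidation of the benzylic chloride with N-methylmorpholine N-oxide (MeCN, rt, NaHCO3 work-up) should give 13.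

Step 7. Over-reduction of the aldehyde during hydrogenolysis, or air oxidation of the hydroquinone to the quinone during isolation, may lower the outcome. The fallback replaces the reductive cleavage by a non-reductive Lewis-acid dealkylation; it sets out from 13 and ends at 14. Treatment with BCl3 and pentamethylbenzene as benzyl cation scavenger (CH2Cl2, −78 °C, MeOH quench) should remove both benzyl groups while the methoxy group (not ortho to the carbonyl), the acetate and the aldehyde stay intact. No new compound is made.

**Further compounds**
F1 | step 4 | 2-[2,5-bis(benzyloxy)-3-methoxyphenyl]ethanol | OCCc1cc(OCc2ccccc2)cc(OC)c1OCc1ccccc1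
F2 | step 4 | (R)-1-[2,5-bis(benzyloxy)-3-methoxyphenyl]pent-4-en-2-ol | C=CC[C@H](Cc1cc(OCc2ccccc2)cc(OC)c1OCc1ccccc1)O
F3 | step 4 | (R,E)-1-[2,5-bis(benzyloxy)-3-methoxyphenyl]tridec-4-en-2-ol | CCCCCCCC/C=C/C[C@H](Cc1cc(OCc2ccccc2)cc(OC)c1OCc1ccccc1)O
F4 | step 6 | (R)-5,8-bis(benzyloxy)-6-methoxy-3-undecylisochromane | CCCCCCCCCCC[C@@H]1Cc2c(OCc3ccccc3)c(OC)cc(OCc3ccccc3)c2CO1
F5 | step 6 | (R)-1-[2,5-bis(benzyloxy)-6-(chloromethyl)-3-methoxyphenyl]tridecan-2-yl acetate | CCCCCCCCCCC[C@H](Cc1c(OCc2ccccc2)c(OC)cc(OCc2ccccc2)c1CCl)OC(C)=O
F0 | step 7 | none | none
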